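**Retrosynthetic overview**

Locants: ring C1 (allylic CH–OAc), C2=C3, C4 (CH–OH), C5 (C–OH carrying C7H2–OBz), C6 (CH–OAc). The strategy rests on the three-carbon unit C7–C5–C6, a dihydroxyacetone (ketose) fragment whose donor carbon C6 and carbonyl carbon C5 sit next to the carbinols C1 and C4.
1. Target ⇒ (desilylation, 1,2-reduction) C4 enone ⇒ (Saegusa–Ito) C4 ketone ⇒ (reductive Nef sequence) C4 nitro compound carrying the C7 benzoate and the C1/C6 acetates.
2. Nitrocyclitol ⇒ dihydroxyacetone phosphate + 4-nitrobutanal: aldolase bond C6–C1, then nitroaldol bond C4–C5, which closes the only ring formed in the route, the carbocycle.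
3. 4-Nitrobutanal ⇐ nitromethane + acrolein; dihydroxyacetone phosphate ⇐ dihydroxyacetone.

Key step: step 3

Assumption: dihydroxyacetone is used as its commercial dimer, which gives the monomer in water, and recombinant L-rhamnulose-1-phosphate aldolase, dihydroxyacetone kinase and acetate kinase are taken as available enzymes.

**Route**

Step 1
Reactants: 1 nitromethane; 2 acrolein
Product: 3 4-nitrobutanal
Conditions: MeNO2 (10 equiv), NaOMe (5 mol%), MeOH, −20 °C, slow addition of 2; AcOH quench; distillation under reduced pressure
Reagents that add atoms: none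
Why: Base-catalysed Michael addition of the nitronate to acrolein, in which the large excess of nitromethane and the low temperature should hold back double addition, acrolein polymerisation and nitroaldol addition to the product aldehyde.

Step 2
Reactants: 4 dihydroxyacetone
Product: 5 dihydroxyacetone phosphate (DHAP)
Conditions: ATP (5 mol%), acetyl phosphate (1.2 equiv), dihydroxyacetone kinase, acetate kinase, MgCl2 (cat.), H2O, pH 7.5, 25 °C; solution assayed and used directly
Reagents that add atoms: acetyl phosphate, CC(=O)OP(=O)(O)O (phosphoryl donor, relayed through catalytic ATP)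
Why: Kinase-catalysed phosphoryl transfer from ATP to one of the two equivalent hydroxyls of 4, with ATP regenerated from ADP by acetate kinase and acetyl phosphate (enzymatic phosphorylation with cofactor recycling).

Step 3
Reactants: 5 dihydroxyacetone phosphate; 3 4-nitrobutanal
Product: 7 [(1R,2R,3S,6S)-1,2,3-trihydroxy-6-nitrocyclohexyl]methyl dihydrogen phosphate (target locants: C1–OH, C4–NO2, C5–OH, C6–OH; 1S,4S,5R,6R), via open-chain aldol adduct 6 (not isolated)
Conditions: L-rhamnulose-1-phosphate aldolase (RhuA, recombinant, Escherichia coli), 3 (1.5 equiv), H2O, pH 7.5, 25 °C, until 6 is consumed; ultrafiltration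
Reagents that add atoms: none
Why: The aldolase binds 5 as its zinc-bound (Z)-enediolate and adds the donor carbon C6 to the aldehyde carbon of 3 with enzyme-fixed facial sense at both partners, forming the C6–C1 bond of open-chain adduct 6 with the 3R,4S (L-threo) ketose pattern, which is 6R,1S in target locants. The nitromethylene of 6 (pKa near 9) is partly ionised at pH 7.5 and its nitronate carbon C4 then adds to the C5 ketone, made electrophilic by its two α-oxygen substituents, in an intramolecular Henry (nitroaldol) reaction that forms the C4–C5 bond and closes the carbocycle in the 6-exo-trig mode. The closest known reaction type is the addition of DHAP to ω-nitro aldehydes on DHAP-dependent aldolases followed by spontaneous nitroaldol cyclisation to nitrocyclitols. C6 and C1 are controlled by the enzyme, whereas C5 and C4 are set under thermodynamic control because the nitroaldol step is reversible in water: the chair with C1–OH, C6–OH, C7 and the nitro group equatorial leaves only the C5–OH axial, hence cis to C6–OH. The step needs clean facial selectivity at the aldehyde carbon, the position at which this aldolase is less strict than at the donor carbon, and it relies on the unbranched aldehyde, which offers no competing substrate bias, and on work-up at full DHAP conversion before the adduct can equilibrate on the enzyme. No protecting group is needed because both bond formations run in water on the free polyol phosphate.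

Step 4
Reactants: 7 nitrocyclitol phosphate
Product: 8 (1R,2R,3S,6S)-1-(hydroxymethyl)-6-nitrocyclohexane-1,2,3-triol
Conditions: acid phosphatase (wheat germ), H2O, pH 4.8, 37 °C; neutralisation, desalting, silica gel
Reagents that add atoms: none
Why: Enzymatic hydrolysis of the phosphate monoester with P–O cleavage at a mildly acidic pH, where neither retro-nitroaldol opening nor dehydration of the β-nitro alcohol should occur and no stereocentre is touched.

Step 5
Reactants: 8 nitro tetrol; 9 benzoyl chloride
Product: 10 [(1R,2R,3S,6S)-1,2,3-trihydroxy-6-nitrocyclohexyl]methyl benzoate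
Conditions: BzCl (1.05 equiv), pyridine, −40 → −20 °C
Reagents that add atoms: none
Why: Kinetically selective O-acylation (nucleophilic acyl substitution) of the single primary hydroxyl C7–OH over the two secondary and the tertiary hydroxyls at low temperature, with a base too weak to open the nitro alcohol.

Step 6
Reactants: 10 monobenzoate
Product: 11 (1S,2R,3R,4S)-3-[(benzoyloxy)methyl]-3-hydroxy-4-nitrocyclohexane-1,2-diyl diacetate (acetates on target C1 and C6, free C5–OH)
Conditions: Ac2O (3 equiv), pyridine, 0 → 23 °C, no DMAP
Reagents that add atoms: acetic anhydride, CC(=O)OC(C)=O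
Why: Standard acetylation of the two secondary hydroxyls, while the axial tertiary C5–OH is not acylated without a nucleophilic catalyst and so cannot become a leaving group β to the nitro group.

Step 7
Reactants: 11 nitro diacetate benzoate
Product: 12 (1S,2R,3R)-3-[(benzoyloxy)methyl]-3-hydroxy-4-(hydroxyimino)cyclohexane-1,2-diyl diacetate (E/Z mixture)
Conditions: SnCl2 (1.5 equiv), PhSH (6 equiv), Et3N (4.5 equiv), MeCN, 23 °C
Reagents that add atoms: none
Why: Reduction of the secondary nitro group by the divalent tin thiolate complex [Et3NH][Sn(SPh)3] stops at the oxime without a free nitronate or a strong base, so retro-nitroaldol opening of C4–C5 and ester cleavage should not compete, and the C4 centre is erased (nitro-to-oxime reduction, first half of a reductive Nef sequence).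

Step 8
Reactants: 12 oxime
Product: 13 (1S,2R,3R)-3-[(benzoyloxy)methyl]-3-hydroxy-4-oxocyclohexane-1,2-diyl diacetate
Conditions: aq. TiCl3 (3 equiv), NH4OAc buffer (pH about 6), THF/H2O, 23 °C
Reagents that add atoms: water, O
Why: Reductive deoximation with buffered TiCl3, in which N–O cleavage gives the imine that hydrolyses to the ketone at a pH that should leave the esters and the α-ketol intact (second half of the reductive Nef sequence).

Step 9
Reactants: 13 ketone
Product: 14 (1S,2R,3R)-3-[(benzoyloxy)methyl]-3,4-bis[(trimethylsilyl)oxy]cyclohex-4-ene-1,2-diyl diacetate (C3=C4 silyl enol ether, C5–OTMS in target locants)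
Conditions: TMSOTf (2.5 equiv), Et3N (3.5 equiv), CH2Cl2, −20 → 0 °C
Reagents that add atoms: trimethylsilyl triflate, C[Si](C)(C)OS(=O)(=O)C(F)(F)F
Why: Soft enolisation and O-silylation, which can only go toward C3 because C5 is quaternary and which caps the tertiary C5–OH as its TMS ether at the same time, with no β-leaving group available to the enol derivative.

Step 10
Reactants: 14 bis-silyl compound
Product: 15 (1S,5R,6R)-5-[(benzoyloxy)methyl]-4-oxo-5-[(trimethylsilyl)oxy]cyclohex-2-ene-1,6-diyl diacetate
Conditions: Pd(OAc)2 (1.05 equiv), MeCN, 23 °C; filtration through Celite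
Reagents that add atoms: none
Why: Saegusa–Ito oxidation through the palladium enolate at C3 and β-hydride elimination from C2, run without phosphine ligands and without base so that the zerovalent palladium formed should neither ionise the allylic C1 acetate nor trigger vinylogous elimination.

Step 11
Reactants: 15 enone
Product: 16 (1S,4S,5S,6R)-5-[(benzoyloxy)methyl]-4-hydroxy-5-[(trimethylsilyl)oxy]cyclohex-2-ene-1,6-diyl diacetate
Conditions: NaBH4 (1.1 equiv), CeCl3·7H2O (1.1 equiv), MeOH, −78 °C; aq. NH4Cl
Reagents that add atoms: none
Why: Luche 1,2-reduction, in which hydride should add axially to the half-chair that holds C1–OAc, C6–OAc and C7 (pseudo)equatorial and the C5–OTMS axial, that is on the face anti to the axial C5–O bond (Felkin–Anh polar model, and the silyl ether blocks chelation), giving the 4S carbinol with C4–OH cis to the C5 oxygen.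

Step 12
Reactants: 16 silyl ether
Product: 17 (1S,4S,5S,6R)-5-[(benzoyloxy)methyl]-4,5-dihydroxycyclohex-2-ene-1,6-diyl diacetate (target)
Conditions: 1 M aq. HCl (0.2 equiv), THF, 0 °C
Reagents that add atoms: none
Why: Acid-catalysed hydrolysis of the labile tertiary trimethylsilyl ether under brief, cold, non-basic conditions that should avoid acyl migration among the neighbouring esters and the freed cis-diol.

**Compound list**

1 | nitromethane | C[N+](=O)[O-] | starting material
2 | acrolein | C=CC=O | starting material
3 | 4-nitrobutanal | O=CCCC[N+](=O)[O-] | intermediate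
4 | dihydroxyacetone (commercial as its dimer) | OCC(=O)CO | starting material
5 | dihydroxyacetone phosphate (3-hydroxy-2-oxopropyl dihydrogen phosphate) | O=C(CO)COP(=O)(O)O | intermediate
6 | (3R,4S)-3,4-dihydroxy-7-nitro-2-oxoheptyl dihydrogen phosphate (open-chain aldol adduct) | O=C(COP(=O)(O)O)[C@H](O)[C@@H](O)CCC[N+](=O)[O-] | intermediate
7 | [(1R,2R,3S,6S)-1,2,3-trihydroxy-6-nitrocyclohexyl]methyl dihydrogen phosphate | O[C@H]1CC[C@H]([N+](=O)[O-])[C@@](O)(COP(=O)(O)O)[C@@H]1O | intermediate
8 | (1R,2R,3S,6S)-1-(hydroxymethyl)-6-nitrocyclohexane-1,2,3-triol | O[C@H]1CC[C@H]([N+](=O)[O-])[C@@](O)(CO)[C@@H]1O | intermediate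
9 | benzoyl chloride | O=C(Cl)c1ccccc1 | starting material
10 | [(1R,2R,3S,6S)-1,2,3-trihydroxy-6-nitrocyclohexyl]methyl benzoate | O[C@H]1CC[C@H]([N+](=O)[O-])[C@@](O)(COC(=O)c2ccccc2)[C@@H]1O | intermediate
11 | (1S,2R,3R,4S)-3-[(benzoyloxy)methyl]-3-hydroxy-4-nitrocyclohexane-1,2-diyl diacetate | CC(=O)O[C@H]1CC[C@H]([N+](=O)[O-])[C@@](O)(COC(=O)c2ccccc2)[C@@H]1OC(C)=O | intermediate
12 | (1S,2R,3R)-3-[(benzoyloxy)methyl]-3-hydroxy-4-(hydroxyimino)cyclohexane-1,2-diyl diacetate (E/Z mixture) | CC(=O)O[C@H]1CCC(=NO)[C@@](O)(COC(=O)c2ccccc2)[C@@H]1OC(C)=O | intermediate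
13 | (1S,2R,3R)-3-[(benzoyloxy)methyl]-3-hydroxy-4-oxocyclohexane-1,2-diyl diacetate | CC(=O)O[C@H]1CCC(=O)[C@@](O)(COC(=O)c2ccccc2)[C@@H]1OC(C)=O | intermediate
14 | (1S,2R,3R)-3-[(benzoyloxy)methyl]-3,4-bis[(trimethylsilyl)oxy]cyclohex-4-ene-1,2-diyl diacetate | CC(=O)O[C@H]1CC=C(O[Si](C)(C)C)[C@@](O[Si](C)(C)C)(COC(=O)c2ccccc2)[C@@H]1OC(C)=O | intermediate
15 | (1S,5R,6R)-5-[(benzoyloxy)methyl]-4-oxo-5-[(trimethylsilyl)oxy]cyclohex-2-ene-1,6-diyl diacetate | CC(=O)O[C@H]1C=CC(=O)[C@@](O[Si](C)(C)C)(COC(=O)c2ccccc2)[C@@H]1OC(C)=O | intermediate
16 | (1S,4S,5S,6R)-5-[(benzoyloxy)methyl]-4-hydroxy-5-[(trimethylsilyl)oxy]cyclohex-2-ene-1,6-diyl diacetate | CC(=O)O[C@H]1C=C[C@H](O)[C@@](O[Si](C)(C)C)(COC(=O)c2ccccc2)[C@@H]1OC(C)=O | intermediate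
17 | (1S,4S,5S,6R)-5-[(benzoyloxy)methyl]-4,5-dihydroxycyclohex-2-ene-1,6-diyl diacetate | CC(=O)O[C@H]1C=C[C@H](O)[C@@](O)(COC(=O)c2ccccc2)[C@@H]1OC(C)=O | target

**Step count and risk**

Total step count: 12. Longest linear sequence: 11 steps (steps 2–12 from dihydroxyacetone; equally steps 1 and 3–12 from nitromethane and acrolein).

Steps most likely to fail:

1. Step 3. Facial selectivity at the aldehyde carbon may erode, giving the C1 epimer through retro-aldol equilibration on the enzyme, or the nitroaldol closure may stay incomplete. The fallback sets out from 3 and 4 and builds the same C6–C1 and C4–C5 bonds without the enzyme. Dihydroxyacetone 4 is silylated (TBSCl, imidazole, DMF) to 1,3-bis[(tert-butyldimethylsilyl)oxy]propan-2-one F1. F1 is added to 3 under catalysis by O-tert-butyl-L-threonine (20 mol%, N-methylpyrrolidone with a little water, 4 °C) through its hydrogen-bonded (Z)-enamine, to give the syn aldol (3R,4S)-1,3-bis[(tert-butyldimethylsilyl)oxy]-4-hydroxy-7-nitroheptan-2-one F2. The sense of induction is the one the enamine model predicts for the L-catalyst and is to be confirmed on the first run, the D-catalyst being equally available. Desilylation (aq. HF, MeCN, 0 °C) gives (3R,4S)-1,3,4-trihydroxy-7-nitroheptan-2-one F3, the phosphate-free analogue of 6. In phosphate buffer at pH 7.5, F3 should close by the same thermodynamically controlled nitroaldol reaction to 8, where the route is rejoined.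

2. Step 7. The ring may open by retro-nitroaldol reaction in the amine-containing medium, or the reduction may stop short or run on to the hydroxylamine. The fallback sets out from 11 and replaces the reductive sequence by an oxidative Nef reaction of a silyl nitronate. TMSOTf and Et3N (CH2Cl2, 0 °C) silylate both the C5–OH and the nitro group to give the C5-O-trimethylsilyl trimethylsilyl nitronate of 11 F4, in which retro-nitroaldol opening is blocked. Oxidation of F4 with mCPBA (CH2Cl2, 0 °C) gives (1S,2R,3R)-3-[(benzoyloxy)methyl]-4-oxo-3-[(trimethylsilyl)oxy]cyclohexane-1,2-diyl diacetate F5. Under the conditions of step 9, F5 gives 14, where the route is rejoined, so steps 7 and 8 are both replaced.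

3. Step 11. Hydride addition may show poor facial selectivity at C4, or conjugate reduction may compete. The fallback sets out from 15 and replaces substrate control by catalyst control: Corey–Bakshi–Shibata reduction with (R)-2-methyl-CBS-oxazaborolidine and catecholborane in toluene at −78 °C. The catalyst enantiomer is chosen for the 4S carbinol on the premise that the quaternary C5 side is the larger carbonyl substituent. This gives 16 directly, and no new compound is made.

**Further compounds**

F1 | step 3 | 1,3-bis[(tert-butyldimethylsilyl)oxy]propan-2-one | CC(C)(C)[Si](C)(C)OCC(=O)CO[Si](C)(C)C(C)(C)C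
F2 | step 3 | (3R,4S)-1,3-bis[(tert-butyldimethylsilyl)oxy]-4-hydroxy-7-nitroheptan-2-one | CC(C)(C)[Si](C)(C)OCC(=O)[C@H](O[Si](C)(C)C(C)(C)C)[C@@H](O)CCC[N+](=O)[O-]
F3 | step 3 | (3R,4S)-1,3,4-trihydroxy-7-nitroheptan-2-one | O=C(CO)[C@H](O)[C@@H](O)CCC[N+](=O)[O-]
F4 | step 7 | C5-O-trimethylsilyl trimethylsilyl nitronate of 11 | CC(=O)O[C@H]1CCC(=[N+]([O-])O[Si](C)(C)C)[C@@](O[Si](C)(C)C)(COC(=O)c2ccccc2)[C@@H]1OC(C)=O
F5 | step 7 | (1S,2R,3R)-3-[(benzoyloxy)methyl]-4-oxo-3-[(trimethylsilyl)oxy]cyclohexane-1,2-diyl diacetate | CC(=O)O[C@H]1CCC(=O)[C@@](O[Si](C)(C)C)(COC(=O)c2ccccc2)[C@@H]1OC(C)=O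
F0 | step 11 | none | none
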